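The four contiguous stereocentres C7–C8–C8'–C7' of the target (C8/C8' trans on the oxolane ring; aryl anti to C9 across C7–C8, syn to C9' across C7'–C8') are read as a 3,6-diarylcyclohex-4-ene-1,2-diester in which a disposable CH=CH bridge joins C7 to C7'. One catalytic enantioselective Diels–Alder reaction of the symmetric (1E,3E)-1,4-bis(4-silyloxy-3-methoxyphenyl)butadiene with dimethyl fumarate forms C7–C8 and C7'–C8' and sets all four centres. The alkene geometries dictate the relative configuration, the chiral Lewis acid the absolute one. Ester reduction, ether closure, ozonolysis and a retentive twofold Baeyer–Villiger oxidation then replace the bridge carbons by the two benzylic hydroxyl groups.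

Key step: step 6

Remark: Ar denotes 4-[(tert-butyldimethylsilyl)oxy]-3-methoxyphenyl; lignan locants (C7, C8, C9, primed for the second half) are used for positions that end up in the target.

Assumption: the facial sense of the catalyst is assigned from the usual binding picture for enoates on an activated oxazaborolidine (s-trans ester, α-C–H···O contact, one face screened by the neighbouring phenyl); on that basis the (R)-diphenylprolinol-derived catalyst is chosen, and the (S)-catalyst would be substituted unchanged if a configurational check on 9 showed the opposite sense.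

Step 1
Reactants: 1 vanillin
Product: 2 4-[(tert-butyldimethylsilyl)oxy]-3-methoxybenzaldehyde
Conditions: TBSCl, imidazole, DMF, 0 °C → rt
Reagents that add atoms: tert-butyldimethylsilyl chloride, CC(C)(C)[Si](C)(C)Cl
Why: Imidazole-promoted O-silylation of the phenol, the only nucleophilic site, should give an aryl silyl ether that withstands every later step up to the final basic methanolysis.

Step 2
Reactants: 2 4-[(tert-butyldimethylsilyl)oxy]-3-methoxybenzaldehyde; 3 (triphenylphosphoranylidene)acetaldehyde
Product: 4 (E)-3-{4-[(tert-butyldimethylsilyl)oxy]-3-methoxyphenyl}prop-2-enal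
Conditions: toluene, 90 °C (2 in slight excess)
Reagents that add atoms: none
Why: Wittig olefination with the stabilised formylmethylene ylide should give the E-enal, and keeping aldehyde 2 in slight excess should suppress a second homologation of the product.

Step 3
Reactants: 2 4-[(tert-butyldimethylsilyl)oxy]-3-methoxybenzaldehyde
Product: 5 {4-[(tert-butyldimethylsilyl)oxy]-3-methoxyphenyl}methanol
Conditions: NaBH4, MeOH/THF, 0 °C
Reagents that add atoms: none
Why: Borohydride reduction of the aryl aldehyde to the benzylic alcohol is fast at 0 °C and should leave the aryl silyl ether untouched.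

Step 4
Reactants: 5 {4-[(tert-butyldimethylsilyl)oxy]-3-methoxyphenyl}methanol
Product: 6 diethyl {4-[(tert-butyldimethylsilyl)oxy]-3-methoxybenzyl}phosphonate
Conditions: ZnI2, P(OEt)3, toluene, 110 °C
Reagents that add atoms: triethyl phosphite, CCOP(OCC)OCC
Why: ZnI2-mediated direct phosphonylation of an electron-rich benzylic alcohol (a Michaelis–Arbuzov-type process: transesterification to the benzyl diethyl phosphite, then Lewis-acid-assisted C–O to C–P rearrangement through the oxygen-stabilised benzylic electrophile) avoids isolating the labile 4-silyloxybenzyl halide.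

Step 5
Reactants: 4 (E)-3-{4-[(tert-butyldimethylsilyl)oxy]-3-methoxyphenyl}prop-2-enal; 6 diethyl {4-[(tert-butyldimethylsilyl)oxy]-3-methoxybenzyl}phosphonate
Product: 7 (1E,3E)-1,4-bis{4-[(tert-butyldimethylsilyl)oxy]-3-methoxyphenyl}buta-1,3-diene
Conditions: NaN(SiMe3)2, THF, −78 °C → rt; recrystallisation
Reagents that add atoms: none
Why: Horner–Wadsworth–Emmons olefination of the benzylic phosphonate anion with the non-enolisable E-enal should form the new styrenyl double bond E (reversible addition, elimination from the more stable adduct), so the crystalline E,E-diene is expected without disturbing the existing alkene.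

Step 6
Reactants: 7 (1E,3E)-1,4-bis{4-[(tert-butyldimethylsilyl)oxy]-3-methoxyphenyl}buta-1,3-diene; 8 dimethyl fumarate
Product: 9 dimethyl (1R,2R,3R,6S)-3,6-bis(Ar)cyclohex-4-ene-1,2-dicarboxylate (aryl groups cis, esters trans, C1 ester trans to the C6 aryl, C2 ester cis to the C3 aryl)
Conditions: (R)-3,3-diphenyl-1-(o-tolyl)tetrahydro-1H,3H-pyrrolo[1,2-c][1,3,2]oxazaborole (20 mol %), AlBr3 (16 mol %, in CH2Br2), CH2Cl2, −78 → −20 °C
Reagents that add atoms: none
Why: Diels–Alder reaction: the boron of the AlBr3-activated oxazaborolidine binds one ester carbonyl of 8 and lowers its LUMO, and the s-cis diene adds in a concerted, asynchronous, suprafacial–suprafacial [4+2] cycloaddition that forms C7–C8 and C7'–C8'. The closest known reaction type is the enantioselective cycloaddition of fumarate esters with dienes catalysed by cationic or Lewis-acid-activated oxazaborolidines. The cyclohexene ring is closed by intermolecular [4+2] annulation, both σ-bonds being made in the same step. C7 and C7' should come out cis because both diene termini are E and the diene reacts on one face, C8 and C8' trans because the fumarate geometry is retained, and the aryl/ester relation (trans at C7/C8, cis at C7'/C8') follows because a trans-dienophile must place one ester endo and the other exo. The absolute configuration is set by the catalyst, whose phenyl group screens the Si,Si face of the bound s-trans fumarate so that the diene should add to the Re,Re face. The only selectivity required is therefore enantiofacial, since the symmetric diene and the C2-symmetric dienophile leave no regiochemical or endo/exo choice, while the electron-rich aryl groups raise the diene HOMO to offset its hindered termini.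

Step 7
Reactants: 9 dimethyl (1R,2R,3R,6S)-3,6-bis(Ar)cyclohex-4-ene-1,2-dicarboxylate
Product: 10 [(1R,2R,3R,6S)-3,6-bis(Ar)cyclohex-4-ene-1,2-diyl]dimethanol
Conditions: i-Bu2AlH (excess), CH2Cl2, −78 → 0 °C; aq. KNaC4H4O6 (tartrate) work-up
Reagents that add atoms: none
Why: Hydride reduction of both esters to the 1,4-diol involves no basic species that could epimerise C8 or C8', and aryl silyl ethers tolerate i-Bu2AlH at or below 0 °C.

Step 8
Reactants: 10 [(1R,2R,3R,6S)-3,6-bis(Ar)cyclohex-4-ene-1,2-diyl]dimethanol
Product: 11 (3aR,4R,7S,7aR)-4,7-bis(Ar)-1,3,3a,4,7,7a-hexahydroisobenzofuran (trans ring fusion)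
Conditions: PPh3, DIAD, THF, 0 °C → rt
Reagents that add atoms: none
Why: Mitsunobu cyclodehydration, in which one primary hydroxyl is activated as its alkoxyphosphonium ion and displaced 5-exo-tet by the other, should close the 9,9'-ether trans-fused to the cyclohexene under neutral conditions that touch no stereocentre.

Step 9
Reactants: 11 (3aR,4R,7S,7aR)-4,7-bis(Ar)-1,3,3a,4,7,7a-hexahydroisobenzofuran
Product: 13 (2S)-2-Ar-2-{(3S,4S)-4-[(1R)-1-Ar-2-oxoethyl]oxolan-3-yl}acetaldehyde (trans-3,4-disubstituted oxolane; used crude), via ozonide 12 (not isolated)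
Conditions: O3/O2, CH2Cl2, −78 °C (Sudan Red 7B end point); then PPh3, −78 °C → rt
Reagents that add atoms: ozone, [O-][O+]=O
Why: Ozonolysis of the only alkene ([3+2] cycloaddition, Criegee fragmentation and recombination to the ozonide, then phosphine reduction) should excise the bridge as two formyl groups under neutral, non-enolising conditions, with the indicator dye keeping excess ozone away from the electron-rich arenes.

Step 10
Reactants: 13 (2S)-2-Ar-2-{(3S,4S)-4-[(1R)-1-Ar-2-oxoethyl]oxolan-3-yl}acetaldehyde
Product: 14 (S)-Ar{(3R,4R)-4-[(R)-Ar(formyloxy)methyl]oxolan-3-yl}methyl formate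
Conditions: mCPBA, Na2HPO4, CH2Cl2, 0 °C → rt
Reagents that add atoms: meta-chloroperoxybenzoic acid, OOC(=O)c1cccc(Cl)c1
Why: Twofold Baeyer–Villiger oxidation, in which the secondary electron-rich benzylic carbon of each Criegee adduct migrates to oxygen in preference to hydride and with retention, should keep C7 and C7' as fixed in step 6 while the buffer protects the acid-labile benzylic formates.

Step 11
Reactants: 14 (S)-Ar{(3R,4R)-4-[(R)-Ar(formyloxy)methyl]oxolan-3-yl}methyl formate
Product: 16 (S)-(4-hydroxy-3-methoxyphenyl){(3R,4R)-4-[(R)-hydroxy(4-hydroxy-3-methoxyphenyl)methyl]oxolan-3-yl}methanol (7S,8R,8'R,7'R; CNP0157038.2), via bis-silyl diol 15 (not isolated)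
Conditions: K2CO3 (0.1 equiv), MeOH, 0 °C; then K2CO3 (2.5 equiv), rt; aq. NH4Cl
Reagents that add atoms: none
Why: Base-catalysed methanolysis should transesterify the formates within minutes, before any phenoxide exists that could expel a benzylic leaving group as a quinone methide, and the larger carbonate charge then cleaves the two aryl silyl ethers without affecting the four stereocentres.

Compound list
1 | vanillin | COc1cc(C=O)ccc1O | starting material
2 | 4-[(tert-butyldimethylsilyl)oxy]-3-methoxybenzaldehyde | COc1cc(C=O)ccc1O[Si](C)(C)C(C)(C)C | intermediate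
3 | (triphenylphosphoranylidene)acetaldehyde | O=CC=P(c1ccccc1)(c1ccccc1)c1ccccc1 | starting material
4 | (E)-3-{4-[(tert-butyldimethylsilyl)oxy]-3-methoxyphenyl}prop-2-enal | COc1cc(/C=C/C=O)ccc1O[Si](C)(C)C(C)(C)C | intermediate
5 | {4-[(tert-butyldimethylsilyl)oxy]-3-methoxyphenyl}methanol | COc1cc(CO)ccc1O[Si](C)(C)C(C)(C)C | intermediate
6 | diethyl {4-[(tert-butyldimethylsilyl)oxy]-3-methoxybenzyl}phosphonate | CCOP(=O)(Cc1ccc(O[Si](C)(C)C(C)(C)C)c(OC)c1)OCC | intermediate
7 | (1E,3E)-1,4-bis{4-[(tert-butyldimethylsilyl)oxy]-3-methoxyphenyl}buta-1,3-diene | COc1cc(/C=C/C=C/c2ccc(O[Si](C)(C)C(C)(C)C)c(OC)c2)ccc1O[Si](C)(C)C(C)(C)C | intermediate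
8 | dimethyl fumarate | COC(=O)/C=C/C(=O)OC | starting material
9 | dimethyl (1R,2R,3R,6S)-3,6-bis(Ar)cyclohex-4-ene-1,2-dicarboxylate | COc1cc([C@H]2C=C[C@@H](c3ccc(O[Si](C)(C)C(C)(C)C)c(OC)c3)[C@@H](C(=O)OC)[C@@H]2C(=O)OC)ccc1O[Si](C)(C)C(C)(C)C | intermediate
10 | [(1R,2R,3R,6S)-3,6-bis(Ar)cyclohex-4-ene-1,2-diyl]dimethanol | COc1cc([C@H]2C=C[C@@H](c3ccc(O[Si](C)(C)C(C)(C)C)c(OC)c3)[C@@H](CO)[C@@H]2CO)ccc1O[Si](C)(C)C(C)(C)C | intermediate
11 | (3aR,4R,7S,7aR)-4,7-bis(Ar)-1,3,3a,4,7,7a-hexahydroisobenzofuran | COc1cc([C@H]2C=C[C@@H](c3ccc(O[Si](C)(C)C(C)(C)C)c(OC)c3)[C@H]4COC[C@H]24)ccc1O[Si](C)(C)C(C)(C)C | intermediate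
12 | ozonide of 11 (1,2,4-trioxolane bridging the former alkene carbons; configuration at the two acetal carbons not defined) | COc1cc([C@H]2C3OOC(O3)[C@@H](c3ccc(O[Si](C)(C)C(C)(C)C)c(OC)c3)[C@H]4COC[C@H]24)ccc1O[Si](C)(C)C(C)(C)C | intermediate
13 | (2S)-2-Ar-2-{(3S,4S)-4-[(1R)-1-Ar-2-oxoethyl]oxolan-3-yl}acetaldehyde | COc1cc([C@@H](C=O)[C@H]2COC[C@@H]2[C@H](c2ccc(O[Si](C)(C)C(C)(C)C)c(OC)c2)C=O)ccc1O[Si](C)(C)C(C)(C)C | intermediate
14 | (S)-Ar{(3R,4R)-4-[(R)-Ar(formyloxy)methyl]oxolan-3-yl}methyl formate | COc1cc([C@@H](OC=O)[C@H]2COC[C@@H]2[C@@H](OC=O)c2ccc(O[Si](C)(C)C(C)(C)C)c(OC)c2)ccc1O[Si](C)(C)C(C)(C)C | intermediate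
15 | (S)-Ar{(3R,4R)-4-[(R)-Ar(hydroxy)methyl]oxolan-3-yl}methanol | COc1cc([C@@H](O)[C@H]2COC[C@@H]2[C@@H](O)c2ccc(O[Si](C)(C)C(C)(C)C)c(OC)c2)ccc1O[Si](C)(C)C(C)(C)C | intermediate
16 | (S)-(4-hydroxy-3-methoxyphenyl){(3R,4R)-4-[(R)-hydroxy(4-hydroxy-3-methoxyphenyl)methyl]oxolan-3-yl}methanol | COc1cc([C@@H](O)[C@H]2COC[C@@H]2[C@@H](O)c2ccc(O)c(OC)c2)ccc1O | target

Total step count: 11. Longest linear sequence: 10 steps (1 → 2 → 5 → 6 → 7 → 9 → 10 → 11 → 13 → 14 → 16); step 2 is the only branch.

Steps most likely to fail, in order of risk: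

First, the cycloaddition of step 6. The hindered 1,4-diaryl diene may react too slowly with the catalyst-bound fumarate at low temperature, and enantiofacial discrimination may erode at the temperature then needed. A stepwise, zwitterionic addition of the very electron-rich styrenyl termini (or their cationic oligomerisation) could also loosen the cis relation of the aryl groups. The fallback keeps the disconnection but moves stereocontrol from the catalyst to a covalently bound auxiliary. Fumaryl chloride and (1S,2R,5S)-menthol (pyridine, CH2Cl2) would give di-(+)-menthyl fumarate F1. This would be combined with diene 7 under Et2AlCl or i-Bu2AlCl in toluene at −40 → −20 °C, where the two menthyl groups shield the same face cooperatively. The resulting dimenthyl cycloadduct F2 is a diastereomer that could be purified by crystallisation. Reduction of F2 with excess i-Bu2AlH (toluene, 0 °C → rt) would release the auxiliary and return to the route at diol 10.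

Second, the oxygen insertion of step 10. The enolisable α-aryl aldehydes may epimerise at C7/C7' before the peracid adds, hydride may migrate in competition (over-oxidation to acids), or the acid by-product may ionise the electron-rich benzylic formates. The fallback replaces the aldehyde Baeyer–Villiger by the ketone version. Dialdehyde 13 would be treated with MeMgBr/CeCl3 (THF, −78 °C, a non-basic addition) to give the bis(1-hydroxyethyl) compound F4, whose carbinol epimers are inconsequential. Dess–Martin oxidation would give the bis(methyl ketone) F5, and Baeyer–Villiger oxidation (mCPBA, NaHCO3, CH2Cl2) should give the bis-acetate F6, since the benzylic carbon migrates in preference to methyl and with retention. Reductive removal of the acetates with i-Bu2AlH at −78 °C avoids any phenoxide and comes back to the route at bis-silyl diol 15, which is desilylated as in the second stage of step 11.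

Third, the alkene cleavage of step 9. Ozone may attack the two silyloxy-methoxyarene rings competitively, and the dialdehyde may epimerise during the reductive work-up. The fallback avoids ozone altogether. Dihydroxylation of 11 with OsO4 (cat.) and N-methylmorpholine N-oxide (acetone/H2O) should occur on the face anti to both aryl groups and give the cis-diol F3. Glycol cleavage with NaIO4 (THF/pH 7 buffer, 0 °C) then returns to the route at dialdehyde 13.

Further compounds
F1 | step 6 | bis[(1S,2R,5S)-2-isopropyl-5-methylcyclohexyl] (E)-but-2-enedioate (di-(+)-menthyl fumarate) | CC(C)[C@H]1CC[C@H](C)C[C@@H]1OC(=O)/C=C/C(=O)O[C@H]1C[C@@H](C)CC[C@@H]1C(C)C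
F2 | step 6 | bis[(1S,2R,5S)-2-isopropyl-5-methylcyclohexyl] (1R,2R,3R,6S)-3,6-bis(Ar)cyclohex-4-ene-1,2-dicarboxylate | COc1cc([C@H]2C=C[C@@H](c3ccc(O[Si](C)(C)C(C)(C)C)c(OC)c3)[C@@H](C(=O)O[C@H]4C[C@@H](C)CC[C@@H]4C(C)C)[C@@H]2C(=O)O[C@H]5C[C@@H](C)CC[C@@H]5C(C)C)ccc1O[Si](C)(C)C(C)(C)C
F3 | step 9 | 5,6-cis-diol of 11: trans-fused 4,7-bis(Ar)octahydroisobenzofuran-5,6-diol with both hydroxyls anti to the aryl groups | COc1cc([C@H]2[C@H](O)[C@H](O)[C@@H](c3ccc(O[Si](C)(C)C(C)(C)C)c(OC)c3)[C@H]4COC[C@H]24)ccc1O[Si](C)(C)C(C)(C)C
F4 | step 10 | bis(1-hydroxyethyl) compound from 13 (each formyl group converted to CH(OH)CH3, carbinol configuration not defined) | COc1cc([C@@H](C(C)O)[C@H]2COC[C@@H]2[C@H](c2ccc(O[Si](C)(C)C(C)(C)C)c(OC)c2)C(C)O)ccc1O[Si](C)(C)C(C)(C)C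
F5 | step 10 | bis(methyl ketone): (3S)-3-Ar-3-{(3S,4S)-4-[(1R)-1-Ar-2-oxopropyl]oxolan-3-yl}propan-2-one | COc1cc([C@@H](C(C)=O)[C@H]2COC[C@@H]2[C@H](c2ccc(O[Si](C)(C)C(C)(C)C)c(OC)c2)C(C)=O)ccc1O[Si](C)(C)C(C)(C)C
F6 | step 10 | bis-acetate: (S)-Ar{(3R,4R)-4-[(R)-Ar(acetoxy)methyl]oxolan-3-yl}methyl acetate | COc1cc([C@@H](OC(C)=O)[C@H]2COC[C@@H]2[C@@H](OC(C)=O)c2ccc(O[Si](C)(C)C(C)(C)C)c(OC)c2)ccc1O[Si](C)(C)C(C)(C)C
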